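The flasks dawn, winter and summer are neighbours that differ in their free base, so before running anything we ask what that difference can be worth.

| setting | dawn | winter | summer |
|---|---|---|---|
| solid electrophile | 0.050 M | 0.050 M | 0.050 M |
| nucleophile | 0.950 equiv | 0.950 equiv | 0.950 equiv |
| free base | 0.800 equiv | 1.00 equiv | 1.40 equiv |
| protic impurity | 5.00 mM | 5.00 mM | 5.00 mM |
| time | 15 min | 15 min | 15 min |

    acid set free + free base ⇌ salt of the base, settled at all times (K1 = 2.6 × 10⁵ M⁻¹)
    nucleophile + acid set free ⇌ protonated nucleophile, settled at all times (K2 = 1400 M⁻¹)
    protic impurity + free base → quenched reagent (k3 = 0.92 M⁻¹ s⁻¹)
    solid electrophile ⇌ electrophile, rate k4*(cs4 - [electrophile]) while solid is left; crystals form when [electrophile] > cs4 (cs4 = 2.8 mM, k4 = 0.0054 s⁻¹)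
    electrophile + nucleophile → acid set free + target (k5 = 0.61 M⁻¹ s⁻¹)
    2 free base → homo dimer (k6 = 0.0062 M⁻¹ s⁻¹)

- for a step with 2 of a species take k times the square, and two of it per event
- given per volume of solution although it is solid: solid electrophile
- at the start none of the solid electrophile is in solution
- what has only dissolved of solid electrophile counts as not reacted
- run time (dawn): 15 min

- part of the solid electrophile that has reacted (what has only dissolved counts as not reacted) at the end, dawn
- part of the solid electrophile that has reacted (what has only dissolved counts as not reacted) at the end, winter
- part of the solid electrophile that has reacted (what has only dissolved counts as not reacted) at the end, summer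
- what raising the equivalents of free base from its lowest to its highest value here does to the part of the solid electrophile that has reacted (what has only dissolved counts as not reacted) (changes below 5 percentage points count as none) (it rises / it falls / no change)

Each target takes one electrophile, and each electrophile must first leave the solid, so we count what the solid can hand over. It dissolves fastest while the solution holds no electrophile, at k4 times cs4, which is 0.907 mM min⁻¹. Over 15 min that comes to 27.2% of the charge, a ceiling on the conversion.

The solution does hold some electrophile, though, and that slows the solid. The nucleophile removes dissolved electrophile with a pseudo-first-order rate constant k5[nucleophile], which at the charged amount is 1.74 min⁻¹, larger than the dissolution coefficient of 0.32 min⁻¹. So [electrophile] soon levels off where entry equals removal, a steady state, at 0.440 mM. Target then forms at 0.765 mM min⁻¹, after a delay of about 0.485 min, the inverse of the two rate constants added. Dissolution is the rate-limiting step here, its coefficient being the smaller of the two.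

Multiplying that rate by the time less the delay, and dividing by the charge, gives what we call the delivered share, the part of the solid reacted while the nucleophile stays near its charge: 22.2%. It should run a little high, because the nucleophile is used as the run goes on: this share takes 11.1 mM of it, less than its charge of 47.5 mM, but enough to slow the removal.

The free base enters through the acid set free, which could otherwise take up nucleophile. Even in dawn, at the charged amounts, K1[free base] is 10400 against 66.5 for K2[nucleophile], so the free base wins that contest. Dawn charges 40.0 mM of free base. In dawn the protic impurity claims 5.00 mM and the acid about 11.1 mM, together less than that charge, while the first half-life of the free base by dimerisation alone at that charge, 33.6 min, is longer than the run. We therefore commit to the same delivered share in each flask and to no change.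

The forecast gives 21.5%, 21.6% and 21.6%, with no change, on the ground that "the base loading barely changes the result". Its figures stand a little below ours.

The simulation gives 21.6%, 21.6% and 21.6%, so no change. In summer at 4.83 min, the half-life of the electrophile by reaction with the nucleophile is 0.43 min, far shorter than the 41 min of the nucleophile by the same step, and the electrophile is made 1.01 times as fast as it is used. Summer stopped at 4.0 min has a delivered share of 5.38%, and that flask stands at 5.32%.

Its constants were set for the occasion.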